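## Retrosynthetic overview

- Feature: in ring C the butyryl carbon C1 lies between C2–OH and C6–OH, C6 is followed by the unsubstituted C5–H, and C2 by the bridge carbon C3 and then C4–OMe. Butyric acid added across an aryne spanning C1/C6, with an alkoxy group at C2, therefore makes the C6–O and C1–C(=O) bonds together.
- Last disconnection: the bond from the ring C CH2 to the free carbon of ring B. Ring C arrives as a benzylic methyl ether, made by oxidising the ring methyl of aspidinol in methanol and ionised by acid in the last step; the partner is the ring A–CH2–ring B dimer.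
- Aspidinol comes from selective BCl3 demethylation of the aryne insertion product; the silylaryl triflate comes from 2,6-dimethoxytoluene in three operations.
- The A–B dimer comes from butyrylfilicinic acid, an iminium CH2 unit and butyrylphloroglucinol, both rings derived from phloroglucinol and butyryl chloride.
- No ring is built in the route: ring C is carried from 2,6-dimethoxytoluene, rings A and B from phloroglucinol. They are joined A–B first, then C.

Key step: step 4

Remark on the chemistry: the target has no stereocentre. Ring A is drawn as one enol tautomer of the triketone and all its tautomers are treated as the same compound. Ring C is numbered as in aspidinol (C1 butyryl, C2 and C6 OH, C3 bridge carbon, C4 OMe, C5 H). The benzyl cation of step 10 is drawn as one resonance form.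

## Route

Step 1
Reactants: 1 2,6-dimethoxytoluene
Product: 3 3,5-dimethoxy-4-methylphenol, via arylboronate 2 (not isolated)
Conditions: [Ir(OMe)(cod)]2 (cat.), dtbpy, B2pin2, THF, 80 °C; then KHSO5 (Oxone), acetone/H2O, rt
Reagents that add atoms: bis(pinacolato)diboron, CC1(C)OB(OC1(C)C)B1OC(C)(C)C(C)(C)O1; potassium peroxymonosulfate, [K+].[O-]S(=O)(=O)OO
Why: Iridium-catalysed aromatic C–H borylation is sterically governed and should go to the only ring C–H without an ortho substituent (para to the methyl group), and the boronate is oxidised in the same flask at the same carbon (one-pot borylation/oxidation to a phenol).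

Step 2
Reactants: 3 3,5-dimethoxy-4-methylphenol
Product: 4 2-bromo-3,5-dimethoxy-4-methylphenol
Conditions: NBS (1.0 equiv), CH2Cl2, −78 °C → 0 °C
Reagents that add atoms: N-bromosuccinimide, O=C1CCC(=O)N1Br
Why: Electrophilic aromatic bromination of a phenol whose para position is blocked by methyl and whose two ortho positions are equivalent, so one equivalent of NBS at low temperature should give the single monobromide.

Step 3
Reactants: 4 2-bromo-3,5-dimethoxy-4-methylphenol
Product: 7 3,5-dimethoxy-4-methyl-2-(trimethylsilyl)phenyl trifluoromethanesulfonate, via aryl silyl ether 5 (not isolated), via lithium silylphenoxide 6 (not isolated)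
Conditions: HMDS, THF, 70 °C, then evaporation; n-BuLi, THF, −100 °C → −78 °C; Tf2O, −100 °C → rt
Reagents that add atoms: hexamethyldisilazane, C[Si](C)(C)N[Si](C)(C)C; n-butyllithium, [Li]CCCC; trifluoromethanesulfonic anhydride, O=S(=O)(OS(=O)(=O)C(F)(F)F)C(F)(F)F
Why: This is the standard route to ortho-silylaryl triflates: O-silylation, bromine–lithium exchange, anionic 1,3-shift of silicon from O to C (retro-Brook rearrangement) and O-triflation of the lithium phenoxide.

Step 4
Reactants: 7 3,5-dimethoxy-4-methyl-2-(trimethylsilyl)phenyl trifluoromethanesulfonate; 8 butyric acid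
Product: 10 1-(6-hydroxy-2,4-dimethoxy-3-methylphenyl)butan-1-one, via aryne 9 (not isolated)
Conditions: CsF (4 equiv), THF, 125 °C, sealed tube
Reagents that add atoms: none
Why: Fluoride attacks silicon and triflate leaves to give aryne 9; butyrate oxygen adds to the aryne carbon whose neighbour is C–H (the former triflate carbon), the aryl anion formed beside the methoxy group attacks the ester carbonyl through a four-membered transition state, and opening of that adduct moves the acyl group from O to C and leaves the cesium phenoxide. The closest known reaction type is the fluoride-induced insertion of arynes into the C–O bond of carboxylic acids, which gives ortho-hydroxyaryl ketones from silylaryl triflates, CsF and the acid in hot THF. No ring is closed and no stereocentre is formed. The step needs regioselective addition across the unsymmetrical aryne, and the methoxy group next to one aryne carbon secures it: its inductive pull distorts the aryne so that the nucleophile enters at the remote carbon and the negative charge develops next to oxygen. It also needs acyl transfer to outrun protonation of the aryl anion, which the aprotic medium, the high temperature and the use of butyrate as its cesium salt without excess free acid should favour.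

Step 5
Reactants: 10 1-(6-hydroxy-2,4-dimethoxy-3-methylphenyl)butan-1-one
Product: 11 1-(2,6-dihydroxy-4-methoxy-3-methylphenyl)butan-1-one (aspidinol)
Conditions: BCl3 (3 equiv), CH2Cl2, −78 °C → rt; then H2O
Reagents that add atoms: none
Why: Lewis acid ether cleavage by BCl3 should select the C2 methoxy group, which is pressed out of conjugation between the butyryl and methyl groups and lies beside the boron-bound carbonyl, while the conjugated C4 methoxy group para to the ketone is left (selective demethylation ortho to an aryl ketone).

Step 6
Reactants: 11 1-(2,6-dihydroxy-4-methoxy-3-methylphenyl)butan-1-one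
Product: 13 1-[2,6-dihydroxy-4-methoxy-3-(methoxymethyl)phenyl]butan-1-one, via quinone methide 12 (not isolated)
Conditions: DDQ (1.0 equiv), MeOH/CH2Cl2, 0 °C
Reagents that add atoms: methanol, CO
Why: DDQ dehydrogenation of a methyl group ortho and para to phenolic OH gives the quinone methide, as known for cresols and for methyl-substituted acylphloroglucinols, and solvent methanol should capture it faster than C5 of unreacted 11 can (benzylic oxidation with solvent trapping); 13 is used without delay.

Step 7
Reactants: 14 phloroglucinol; 15 butyryl chloride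
Product: 16 1-(2,4,6-trihydroxyphenyl)butan-1-one (butyrylphloroglucinol)
Conditions: AlCl3, PhNO2/CH2Cl2, 0 °C → 50 °C; aq. HCl
Reagents that add atoms: none
Why: Friedel–Crafts C-acylation of phloroglucinol stops after one acyl group because the chelated ketone deactivates the ring.

Step 8
Reactants: 16 1-(2,4,6-trihydroxyphenyl)butan-1-one
Product: 17 2-butanoyl-3,5-dihydroxy-4,4-dimethylcyclohexa-2,5-dien-1-one (butyrylfilicinic acid)
Conditions: NaOMe, MeI (2 equiv), MeOH, 0 °C → rt
Reagents that add atoms: iodomethane, CI
Why: C-alkylation of the acylphloroglucinol polyanion with a second methylation at the same ring carbon gives the dearomatised geminal dimethyl trione, a known entry to acylfilicinic acids, with under- and over-methylated material removed by chromatography.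

Step 9
Reactants: 17 2-butanoyl-3,5-dihydroxy-4,4-dimethylcyclohexa-2,5-dien-1-one; 16 1-(2,4,6-trihydroxyphenyl)butan-1-one
Product: 20 2-butanoyl-6-[(3-butanoyl-2,4,6-trihydroxyphenyl)methyl]-3,5-dihydroxy-4,4-dimethylcyclohexa-2,5-dien-1-one (ring A–ring B dimer), via Mannich base 18 (not isolated), via methylene trione 19 (not isolated)
Conditions: Me2N=CH2+ I− (1.0 equiv), MeCN, rt; then 16 (3 equiv), 60 °C
Reagents that add atoms: N,N-dimethylmethyleneiminium iodide, C=[N+](C)C.[I-]
Why: Mannich reaction at the only free enol carbon of 17, loss of dimethylamine to the exocyclic enone and Michael addition of a ring carbon of 16 (alkylation by a Mannich base) should give the unsymmetrical dimer, with excess 16 preventing a second alkylation of ring B.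

Step 10
Reactants: 13 1-[2,6-dihydroxy-4-methoxy-3-(methoxymethyl)phenyl]butan-1-one; 20 2-butanoyl-6-[(3-butanoyl-2,4,6-trihydroxyphenyl)methyl]-3,5-dihydroxy-4,4-dimethylcyclohexa-2,5-dien-1-one
Product: 22 2-butanoyl-6-[[3-butanoyl-5-[(3-butanoyl-2,4-dihydroxy-6-methoxyphenyl)methyl]-2,4,6-trihydroxyphenyl]methyl]-3,5-dihydroxy-4,4-dimethylcyclohexa-2,5-dien-1-one (target), via hydroxybenzyl cation 21 (not isolated)
Conditions: 20 (2 equiv), TsOH·H2O (10 mol %), 1,4-dioxane, 40 °C, slow addition of 13
Reagents that add atoms: none
Why: TsOH protonates the benzylic ether oxygen of 13, methanol leaves, and the benzyl cation 21, stabilised by the ortho C2–OH, the ortho C4–OMe and the para C6–OH, should alkylate the only free aromatic carbon of 20, on ring B, which then rearomatises (Friedel–Crafts benzylation by a benzylic ether), with excess 20, slow addition of 13 and the low acid loading working against self-alkylation and bridge exchange.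

## Compound list

1 | 2,6-dimethoxytoluene | COc1cccc(OC)c1C | starting material
2 | 2-(3,5-dimethoxy-4-methylphenyl)-4,4,5,5-tetramethyl-1,3,2-dioxaborolane | COc1cc(B2OC(C)(C)C(C)(C)O2)cc(OC)c1C | intermediate (not isolated)
3 | 3,5-dimethoxy-4-methylphenol | COc1cc(O)cc(OC)c1C | intermediate
4 | 2-bromo-3,5-dimethoxy-4-methylphenol | COc1cc(O)c(Br)c(OC)c1C | intermediate
5 | (2-bromo-3,5-dimethoxy-4-methylphenoxy)trimethylsilane | COc1cc(O[Si](C)(C)C)c(Br)c(OC)c1C | intermediate (not isolated)
6 | lithium 3,5-dimethoxy-4-methyl-2-(trimethylsilyl)phenolate | COc1cc([O-])c([Si](C)(C)C)c(OC)c1C.[Li+] | intermediate (not isolated)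
7 | 3,5-dimethoxy-4-methyl-2-(trimethylsilyl)phenyl trifluoromethanesulfonate | COc1cc(OS(=O)(=O)C(F)(F)F)c([Si](C)(C)C)c(OC)c1C | intermediate
8 | butyric acid | CCCC(=O)O | starting material
9 | 3,5-dimethoxy-4-methylbenzyne (1,2-didehydro-3,5-dimethoxy-4-methylbenzene) | COC1=C(C)C(OC)=CC#C1 | intermediate (not isolated)
10 | 1-(6-hydroxy-2,4-dimethoxy-3-methylphenyl)butan-1-one | CCCC(=O)c1c(O)cc(OC)c(C)c1OC | intermediate
11 | 1-(2,6-dihydroxy-4-methoxy-3-methylphenyl)butan-1-one (aspidinol) | CCCC(=O)c1c(O)cc(OC)c(C)c1O | intermediate
12 | 2-butanoyl-3-hydroxy-5-methoxy-4-methylidenecyclohexa-2,5-dien-1-one (quinone methide, para tautomer drawn) | CCCC(=O)C1=C(O)C(=C)C(OC)=CC1=O | intermediate (not isolated)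
13 | 1-[2,6-dihydroxy-4-methoxy-3-(methoxymethyl)phenyl]butan-1-one | CCCC(=O)c1c(O)cc(OC)c(COC)c1O | intermediate
14 | phloroglucinol | Oc1cc(O)cc(O)c1 | starting material
15 | butyryl chloride | CCCC(Cl)=O | starting material
16 | 1-(2,4,6-trihydroxyphenyl)butan-1-one | CCCC(=O)c1c(O)cc(O)cc1O | intermediate
17 | 2-butanoyl-3,5-dihydroxy-4,4-dimethylcyclohexa-2,5-dien-1-one | CCCC(=O)C1=C(O)C(C)(C)C(O)=CC1=O | intermediate
18 | 2-butanoyl-6-[(dimethylamino)methyl]-3,5-dihydroxy-4,4-dimethylcyclohexa-2,5-dien-1-one | CCCC(=O)C1=C(O)C(C)(C)C(O)=C(CN(C)C)C1=O | intermediate (not isolated)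
19 | 2-butanoyl-3-hydroxy-4,4-dimethyl-6-methylidenecyclohex-2-ene-1,5-dione | CCCC(=O)C1=C(O)C(C)(C)C(=O)C(=C)C1=O | intermediate (not isolated)
20 | 2-butanoyl-6-[(3-butanoyl-2,4,6-trihydroxyphenyl)methyl]-3,5-dihydroxy-4,4-dimethylcyclohexa-2,5-dien-1-one | CCCC(=O)C1=C(O)C(C)(C)C(O)=C(Cc2c(O)cc(O)c(C(=O)CCC)c2O)C1=O | intermediate
21 | (3-butanoyl-2,4-dihydroxy-6-methoxyphenyl)methylium (oxygen-stabilised benzyl cation) | CCCC(=O)c1c(O)cc(OC)c([CH2+])c1O | intermediate (not isolated)
22 | 2-butanoyl-6-[[3-butanoyl-5-[(3-butanoyl-2,4-dihydroxy-6-methoxyphenyl)methyl]-2,4,6-trihydroxyphenyl]methyl]-3,5-dihydroxy-4,4-dimethylcyclohexa-2,5-dien-1-one | CCCC(=O)C1=C(O)C(C)(C)C(O)=C(Cc2c(O)c(Cc3c(OC)cc(O)c(C(=O)CCC)c3O)c(O)c(C(=O)CCC)c2O)C1=O | target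

## Step count and risks

Total step count: 10. Longest linear sequence: 7 (steps 1–6 and 10, from 2,6-dimethoxytoluene).

Steps most likely to fail:

1. Step 10. The benzyl cation may be captured by C5 of its own precursor, and the methylene bridge of 20 may be cleaved and re-formed under acid, giving scrambled oligomers. Fallback, inverting the order of assembly: it sets out from 13, with 16 as partner. Compound 13 is added slowly to a large excess of the monomer 16 (TsOH·H2O cat., 1,4-dioxane, 40 °C) to give the ring B–ring C dimer 1-[3-[(3-butanoyl-2,4,6-trihydroxyphenyl)methyl]-2,6-dihydroxy-4-methoxyphenyl]butan-1-one F1. Mannich base 18, made from 17 and Me2N=CH2+ I− as in step 9, is then warmed with F1 in MeCN without acid, so that methylene trione 19 is trapped by the free carbon of the trihydroxylated ring B, which is more nucleophilic than C5 of ring C. The sequence comes back to the route at 22.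

2. Step 6. The benzylic ether may be oxidised further to the aldehyde, or the free phenol may undergo oxidative coupling instead of clean hydride loss from the methyl group. Fallback by radical halogenation instead of quinone oxidation: it sets out from 11. Both phenols are acetylated (Ac2O, pyridine) to 2-butanoyl-5-methoxy-4-methyl-1,3-phenylene diacetate F2. Wohl–Ziegler bromination (NBS, AIBN, PhCF3, 80 °C) gives 4-(bromomethyl)-2-butanoyl-5-methoxy-1,3-phenylene diacetate F3. K2CO3 in MeOH at 0 °C then removes both acetates and replaces bromide by methoxide, coming back to the route at 13.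

3. Step 4. The aryl anion may be protonated before the acyl group migrates, so that the aryl ester forms instead of the ketone, and the product phenoxide may be arylated by further aryne. Fallback without an aryne: it sets out from 3. The phenol is acylated with 15 (Et3N, CH2Cl2) to 3,5-dimethoxy-4-methylphenyl butanoate F4. Fries rearrangement (BF3·OEt2, heat) moves the butyryl group to one of the two equivalent ortho positions, the para position being blocked by methyl, coming back to the route at 10. Ester formed as by-product in step 4 is the same compound and can be sent through the same rearrangement.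

## Further compounds

F1 | step 10 | 1-[3-[(3-butanoyl-2,4,6-trihydroxyphenyl)methyl]-2,6-dihydroxy-4-methoxyphenyl]butan-1-one | CCCC(=O)c1c(O)cc(O)c(Cc2c(OC)cc(O)c(C(=O)CCC)c2O)c1O
F2 | step 6 | 2-butanoyl-5-methoxy-4-methyl-1,3-phenylene diacetate | CCCC(=O)c1c(OC(C)=O)cc(OC)c(C)c1OC(C)=O
F3 | step 6 | 4-(bromomethyl)-2-butanoyl-5-methoxy-1,3-phenylene diacetate | CCCC(=O)c1c(OC(C)=O)cc(OC)c(CBr)c1OC(C)=O
F4 | step 4 | 3,5-dimethoxy-4-methylphenyl butanoate | CCCC(=O)Oc1cc(OC)c(C)c(OC)c1
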